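**Plan**

- Retrosynthesis: the quinone is taken back to its 2,3-dihydro form and the C2–C3 bond of ring B is cut, which leaves an ortho-diacylbenzene. The bond from ring A to C4 is cut next (aryllithium plus N-methoxy-N-methylamide). The C42 acid is traced to solanesol by excising C1–C2 and the C3 methyl group.
- Enabling feature: C2 (methyl-bearing) and C3 (chain-bearing) of ring B are each the alpha carbon of one of the carbonyls C1 and C4, and these carbonyls sit ortho to each other on benzo ring A. Ring B is therefore the union of two enolate alpha carbons.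
- Forward order: solanesol is degraded to the amide of octaprenylacetic acid (steps 1–4). The complete chain is joined to ring A as a ketone (step 6) before ring B exists. Ring B is closed in step 8 and aromatised and oxidised in step 9.
- Stereochemistry: the seven E alkenes come unchanged from all-E solanesol. The two sp3 centres made in step 8 are racemic and are erased in step 9; the target has no stereocentre.

Key step: step 8

Assumption: commercial solanesol is taken to be the all-E nonaprenol, so its seven distal E alkenes pass unchanged into the target.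

Shorthand: octaprenyl = (2E,6E,10E,14E,18E,22E,26E)-3,7,11,15,19,23,27,31-octamethyldotriaconta-2,6,10,14,18,22,26,30-octaen-1-yl.

**Route**

Step 1
Reactants: 1 solanesol (all-E-nonaprenol)
Product: 2 rac-(2R,3R)-2,3-epoxysolanesol (trans epoxide)
Conditions: VO(acac)2 (2 mol%), t-BuOOH (1.3 equiv, decane), toluene, 0 °C to rt
Reagents that add atoms: tert-butyl hydroperoxide, CC(C)(C)OO
Why: Hydroxyl-directed, vanadium-catalysed epoxidation should act only on the C2=C3 alkene next to the free alcohol and leave the eight remote trisubstituted alkenes untouched; syn oxygen transfer to the E alkene gives the trans epoxide as a racemate, and both centres are destroyed again in step 2.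

Step 2
Reactants: 2 rac-(2R,3R)-2,3-epoxysolanesol
Product: 3 octaprenylacetone (bombiprenone)
Conditions: H5IO6 (2.2 equiv), THF–H2O (10:1), 0 °C to rt
Reagents that add atoms: water, O
Why: Periodic acid should hydrate the epoxide at its tertiary carbon and then cleave both C–C bonds of the resulting 1,2,3-triol (Malaprade glycol cleavage), so that C1 and C2 are excised and C3 remains as the methyl ketone, isolated alkenes being inert to this reagent.

Step 3
Reactants: 3 octaprenylacetone
Product: 4 octaprenylacetic acid
Conditions: NaOBr (3.3 equiv, preformed from Br2 and aq. NaOH at 0 °C), dioxane–H2O, 0 °C to rt; Na2SO3; then 1 M HCl to pH 3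
Reagents that add atoms: sodium hydroxide, [Na+].[OH-]
Why: Haloform reaction, in which the methyl group is tribrominated through its enolate and hydroxide cleaves the tribromomethyl ketone to the carboxylate; in strong alkali hypobromite should attack the enolate far faster than the isolated alkenes, as in the degradation of terpenoid methyl ketones.

Step 4
Reactants: 4 octaprenylacetic acid; 5 N,O-dimethylhydroxylamine hydrochloride
Product: 6 N-methoxy-N-methylamide of octaprenylacetic acid
Conditions: EDC·HCl (1.3 equiv), HOBt (cat.), iPr2NEt (2.5 equiv), CH2Cl2, 0 °C to rt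
Reagents that add atoms: none
Why: Carbodiimide-mediated amide coupling through the hydroxybenzotriazole active ester, the hindered base freeing the hydroxylamine from its salt while nothing else in 4 reacts.

Step 5
Reactants: 7 2'-bromopropiophenone
Product: 8 2-(2-bromophenyl)-2-ethyl-1,3-dioxolane
Conditions: ethylene glycol (3 equiv), p-TsOH·H2O (cat.), toluene, reflux, azeotropic removal of water
Reagents that add atoms: ethylene glycol, OCCO
Why: Acid-catalysed ketalisation driven by removal of water masks the ketone as a dioxolane that is stable to organolithium reagents.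

Step 6
Reactants: 8 2-(2-bromophenyl)-2-ethyl-1,3-dioxolane; 6 N-methoxy-N-methylamide of octaprenylacetic acid
Product: 10 1-[2-(2-ethyl-1,3-dioxolan-2-yl)phenyl]-2-(all-E-octaprenyl)ethan-1-one, via aryllithium 9 (not isolated)
Conditions: 8 (1.3 equiv), n-BuLi (1.25 equiv), THF, −78 °C; then 6, −78 to 0 °C; aq. NH4Cl
Reagents that add atoms: none
Why: Bromine–lithium exchange at −78 °C gives aryllithium 9, held by the neighbouring dioxolane oxygens, which should add only once to the N-methoxy-N-methylamide because the chelated adduct does not collapse before the quench (Weinreb ketone synthesis), forming the bond from ring A to C4.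

Step 7
Reactants: 10 1-[2-(2-ethyl-1,3-dioxolan-2-yl)phenyl]-2-(all-E-octaprenyl)ethan-1-one
Product: 11 1-[2-(all-E-octaprenylacetyl)phenyl]propan-1-one
Conditions: 2 M aq. HCl–THF (1:4), rt
Reagents that add atoms: water, O
Why: Acid-catalysed ketal hydrolysis at room temperature should free the second ketone, the dilute aqueous acid being too weak to protonate the trisubstituted alkenes or to drive aldol closure of the ortho-diacylbenzene.

Step 8
Reactants: 11 1-[2-(all-E-octaprenylacetyl)phenyl]propan-1-one
Product: 13 rac-(2S,3S)-2-methyl-3-(all-E-octaprenyl)-2,3-dihydronaphthalene-1,4-dione (trans-2,3-dihydromenaquinone-8), via dilithium bis-enolate 12 (not isolated)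
Conditions: LiN(SiMe3)2 (2.3 equiv), THF, −78 °C, slow inverse addition of 11 (final 0.02 M); then CuCl2 (2.3 equiv) in DMF, −78 °C; aq. NH4Cl at −78 °C
Reagents that add atoms: none
Why: Proposed new method: two equivalents of LiN(SiMe3)2 should convert 11 into the dilithium bis-enolate 12; CuCl2 (divalent copper) oxidises one enolate to an alpha-keto radical, this radical bonds to the alpha carbon of the neighbouring enolate, and a second one-electron oxidation of the resulting ketyl gives the 1,4-diketone and two CuCl. The closest known reaction type is the intramolecular oxidative coupling of ketone bis-enolates to cyclic 1,4-diketones with CuCl2 or iodine, which has not been used to close the carbonyl-containing ring of an ortho-diacylarene. Ring B closes as a six-membered ring by a formally 6-endo-trig attack of the C2 radical on C3 of the C3=C4 enolate, made easy because both acyl groups twist out of the plane of ring A and turn the p orbitals of C2 and C3 towards each other. C2 and C3 become stereocentres with no chiral element present, so 13 is racemic; the trans relationship is expected because the methyl group and the chain avoid each other during bond formation and can equilibrate through the enol, and a cis epimer would do no harm since both centres vanish in step 9. The step needs double deprotonation to outrun aldol closure of a mono-enolate onto the neighbouring ketone, which slow inverse addition to excess base at −78 °C and the strained 5-(enolendo)-exo-trig geometry of that aldol should secure, and it needs intramolecular to beat intermolecular coupling, which the ortho-phenylene tether and high dilution secure. The eight isolated alkenes are far too hard to oxidise to compete with the enolates for CuCl2.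

Step 9
Reactants: 13 rac-(2S,3S)-2-methyl-3-(all-E-octaprenyl)-2,3-dihydronaphthalene-1,4-dione
Product: 15 menaquinone-8, via menaquinol-8 14 (not isolated)
Conditions: DBU (0.2 equiv), degassed THF, 0 °C, argon; AcOH (0.25 equiv); then Ag2O (2 equiv), MgSO4, Et2O, rt, dark
Reagents that add atoms: none
Why: Base-catalysed enolisation should convert the diketone into its aromatic tautomer menaquinol-8 (keto–enol tautomerism, both sp3 centres erased), and after neutralisation Ag2O performs the classical oxidation of a naphthohydroquinone to the quinone without touching the E alkenes.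

**Compound list**

1 | solanesol (all-E-nonaprenol) | OC/C=C(\C)CC/C=C(\C)CC/C=C(\C)CC/C=C(\C)CC/C=C(\C)CC/C=C(\C)CC/C=C(\C)CC/C=C(\C)CCC=C(C)C | starting material
2 | rac-(2R,3R)-2,3-epoxysolanesol (trans epoxide, CH2OH and chain on opposite faces) | OC[C@H]1O[C@]1(C)CC/C=C(\C)CC/C=C(\C)CC/C=C(\C)CC/C=C(\C)CC/C=C(\C)CC/C=C(\C)CC/C=C(\C)CCC=C(C)C | intermediate
3 | octaprenylacetone, (5E,9E,13E,17E,21E,25E,29E)-6,10,14,18,22,26,30,34-octamethylpentatriaconta-5,9,13,17,21,25,29,33-octaen-2-one (bombiprenone) | CC(=O)CC/C=C(\C)CC/C=C(\C)CC/C=C(\C)CC/C=C(\C)CC/C=C(\C)CC/C=C(\C)CC/C=C(\C)CCC=C(C)C | intermediate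
4 | octaprenylacetic acid, (4E,8E,12E,16E,20E,24E,28E)-5,9,13,17,21,25,29,33-octamethyltetratriaconta-4,8,12,16,20,24,28,32-octaenoic acid | OC(=O)CC/C=C(\C)CC/C=C(\C)CC/C=C(\C)CC/C=C(\C)CC/C=C(\C)CC/C=C(\C)CC/C=C(\C)CCC=C(C)C | intermediate
5 | N,O-dimethylhydroxylamine hydrochloride | CNOC.Cl | starting material
6 | N-methoxy-N-methylamide of octaprenylacetic acid (all-E) | CON(C)C(=O)CC/C=C(\C)CC/C=C(\C)CC/C=C(\C)CC/C=C(\C)CC/C=C(\C)CC/C=C(\C)CC/C=C(\C)CCC=C(C)C | intermediate
7 | 2'-bromopropiophenone | CCC(=O)c1ccccc1Br | starting material
8 | 2-(2-bromophenyl)-2-ethyl-1,3-dioxolane | CCC1(OCCO1)c1ccccc1Br | intermediate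
9 | [2-(2-ethyl-1,3-dioxolan-2-yl)phenyl]lithium | CCC1(OCCO1)c1ccccc1[Li] | intermediate (not isolated)
10 | 1-[2-(2-ethyl-1,3-dioxolan-2-yl)phenyl]-2-(all-E-octaprenyl)ethan-1-one | CCC1(OCCO1)c1ccccc1C(=O)CC/C=C(\C)CC/C=C(\C)CC/C=C(\C)CC/C=C(\C)CC/C=C(\C)CC/C=C(\C)CC/C=C(\C)CCC=C(C)C | intermediate
11 | 1-[2-(all-E-octaprenylacetyl)phenyl]propan-1-one | CCC(=O)c1ccccc1C(=O)CC/C=C(\C)CC/C=C(\C)CC/C=C(\C)CC/C=C(\C)CC/C=C(\C)CC/C=C(\C)CC/C=C(\C)CCC=C(C)C | intermediate (key-step precursor)
12 | dilithium bis-enolate of 11, drawn as the Z,Z isomer (enolate geometry is lost on coupling) | C/C=C(\O[Li])c1ccccc1/C(O[Li])=C/C/C=C(\C)CC/C=C(\C)CC/C=C(\C)CC/C=C(\C)CC/C=C(\C)CC/C=C(\C)CC/C=C(\C)CCC=C(C)C | intermediate (not isolated)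
13 | rac-(2S,3S)-2-methyl-3-(all-E-octaprenyl)-2,3-dihydronaphthalene-1,4-dione (trans; one enantiomer drawn) | C[C@H]1[C@H](C/C=C(\C)CC/C=C(\C)CC/C=C(\C)CC/C=C(\C)CC/C=C(\C)CC/C=C(\C)CC/C=C(\C)CCC=C(C)C)C(=O)c2ccccc2C1=O | intermediate (key-step product)
14 | menaquinol-8, 2-methyl-3-(all-E-octaprenyl)naphthalene-1,4-diol | Cc1c(C/C=C(\C)CC/C=C(\C)CC/C=C(\C)CC/C=C(\C)CC/C=C(\C)CC/C=C(\C)CC/C=C(\C)CCC=C(C)C)c(O)c2ccccc2c1O | intermediate (not isolated)
15 | menaquinone-8, 2-methyl-3-(all-E-octaprenyl)naphthalene-1,4-dione | CC(C)=CCC/C(C)=C/CC/C(C)=C/CC/C(C)=C/CC/C(C)=C/CC/C(C)=C/CC/C(C)=C/CC/C(C)=C/CC1=C(C)C(=O)c2ccccc2C1=O | target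

**Step count and risks**

Total steps: 9. Longest linear sequence: 8 steps (1–4 and 6–9, from solanesol); step 5 is the one-step side branch.

Steps most likely to fail:

1. Step 8 (proposed new method). A mono-enolate may close onto the neighbouring ketone by aldol addition before the second deprotonation, or the alpha-keto radical may be chlorinated or couple between molecules. The fallback uses known chemistry and sets out from 11. Soft enolisation with Me3SiOTf and Et3N in CH2Cl2 at 0 °C, in which no metal enolate ever faces a ketone, should give the bis(trimethylsilyl enol ether) F1. Oxidation of F1 with (NH4)2Ce(NO3)6 (tetravalent cerium) and NaHCO3 in MeCN–THF at −30 °C is the established coupling of silyl enol ethers to 1,4-diketones through an enol ether radical cation, known in intramolecular form. It should form the same C2–C3 bond and return to the route at 13.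

2. Step 3. Electrophilic bromine may add to the trisubstituted alkenes, or the two-phase mixture may stall at partly brominated ketones. The fallback sets out from 3. Kinetic deprotonation on the methyl side with LiN(iPr)2 in THF at −78 °C and hydroxylation of the enolate with 2-(phenylsulfonyl)-3-phenyloxaziridine should give the 1-hydroxy ketone F2. Cleavage of this alpha-ketol with NaIO4 in THF–H2O removes C1 as formaldehyde and returns to the route at 4, with no halogen present at any stage.

3. Step 2. Acid-induced rearrangement of the tertiary epoxide (hydride shift or participation of the C6=C7 alkene) may compete with hydration and cleavage. The fallback sets out from 1 and works under basic instead of acidic conditions. Oxidation with activated MnO2 in hexane should give solanesal F3. Retro-aldol cleavage of F3 with aq. K2CO3 in dioxane at reflux under a nitrogen sweep that removes acetaldehyde, as in the conversion of citral into methylheptenone, returns to the route at 3.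

**Further compounds**

F1 | step 8 | 1-[(1Z)-1-(trimethylsilyloxy)prop-1-en-1-yl]-2-[(1Z)-1-(trimethylsilyloxy)-2-(all-E-octaprenyl)ethenyl]benzene | C/C=C(\O[Si](C)(C)C)c1ccccc1/C(O[Si](C)(C)C)=C/C/C=C(\C)CC/C=C(\C)CC/C=C(\C)CC/C=C(\C)CC/C=C(\C)CC/C=C(\C)CC/C=C(\C)CCC=C(C)C
F2 | step 3 | (5E,9E,13E,17E,21E,25E,29E)-1-hydroxy-6,10,14,18,22,26,30,34-octamethylpentatriaconta-5,9,13,17,21,25,29,33-octaen-2-one | OCC(=O)CC/C=C(\C)CC/C=C(\C)CC/C=C(\C)CC/C=C(\C)CC/C=C(\C)CC/C=C(\C)CC/C=C(\C)CCC=C(C)C
F3 | step 2 | solanesal (all-E-nonaprenal) | O=C/C=C(\C)CC/C=C(\C)CC/C=C(\C)CC/C=C(\C)CC/C=C(\C)CC/C=C(\C)CC/C=C(\C)CC/C=C(\C)CCC=C(C)C
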